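**Strategy**

Everything rests on cutting ring A (the epoxycyclohexenone) at C2, the nitrogen-bearing carbon that lies between the C1 carbonyl and the C3 methine. Removing C2 leaves an epoxy cyclopentanone whose only enolisable α-carbon is the future C3, so insertion of dibromocarbene into its silyl enol ether enlarges the five-membered ring to ring A in one operation and leaves bromine on C2 for the later C–N coupling. The precursor is the enantiopure bis(triethylsilyl) derivative of a syn-epoxy hydroxy cyclopentanone (enol ether plus tertiary silyl ether) bearing a silyl-capped ethynyl group at the future C4; the alkyne is the anchor for the trienamide arm reaching ring B.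

Key step: step 6

**Remarks on the chemistry**

- Numbering: ring A is the cyclohexenone (C1 carbonyl, C2 nitrogen-bearing carbon, C3 methine, C4 carbinol carbon, C5 and C6 oxirane carbons); ring B is the aminocyclopentenone.
- Assumption: ring B is handled as its enol tautomer, 2-amino-3-hydroxycyclopent-2-en-1-one, the form written in the target.
- Configuration check: the target core is (1S,5S,6R) in 7-oxabicyclo[4.1.0]heptane numbering, with the C4 hydroxyl and the oxirane on one face and the carbon chain on the other. The (R)-enantiomer of 1 leads to exactly this series when the acetylide adds anti to the silyloxy group and the epoxidation is directed by the new hydroxyl. The C4 descriptor reads R while the substituent is an alkyne or a stannylvinyl group and S in the target, only because the CIP priorities change. The side-chain centre is 6R, which requires the (R)-configured benzyl oxazolidinone. No structure needed correction.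

**Route**

Step 1
Reactants: 1 (R)-4-[(tert-butyldimethylsilyl)oxy]cyclopent-2-en-1-one; 2 (triisopropylsilyl)acetylene
Product: 4 (1S,4R)-4-[(tert-butyldimethylsilyl)oxy]-1-[(triisopropylsilyl)ethynyl]cyclopent-2-en-1-ol (hydroxyl cis to the silyloxy group), via lithium (triisopropylsilyl)acetylide 3 (not isolated)
Conditions: 2, n-BuLi, THF, −78 °C; then 1, −78 °C; H2O quench
Reagents that add atoms: none
Why: 1,2-addition of a lithium acetylide to the enone carbonyl, in which the C4 silyloxy group shields its own face so that the nucleophile should enter anti to it and set the carbinol centre with OH cis to the silyl ether, any minor epimer being removable by chromatography.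

Step 2
Reactants: 4
Product: 5 (1R,2R,4R,5S)-4-[(tert-butyldimethylsilyl)oxy]-2-[(triisopropylsilyl)ethynyl]-6-oxabicyclo[3.1.0]hexan-2-ol (oxirane on the face of both oxygen substituents)
Conditions: VO(acac)2 (cat.), t-BuOOH, CH2Cl2, 0 °C → rt
Reagents that add atoms: tert-butyl hydroperoxide, CC(C)(C)OO
Why: Vanadium-catalysed hydroxyl-directed epoxidation of an allylic alcohol, in which the bound tertiary alkoxide delivers the peroxide oxygen to its own face and thereby sets both oxirane centres syn to the carbinol oxygen, while the electron-poor silylalkyne is left alone.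

Step 3
Reactants: 5
Product: 6 (1R,2R,4R,5R)-2-[(triisopropylsilyl)ethynyl]-6-oxabicyclo[3.1.0]hexane-2,4-diol
Conditions: HF·pyridine, pyridine, THF, 0 °C → rt
Reagents that add atoms: none
Why: Fluoride-mediated cleavage of the secondary silyl ether under pyridine-buffered conditions, which should spare the C(sp)–Si bond and the oxirane and touches no stereocentre (the C5 descriptor changes by CIP priority only).

Step 4
Reactants: 6
Product: 7 (1S,4R,5R)-4-hydroxy-4-[(triisopropylsilyl)ethynyl]-6-oxabicyclo[3.1.0]hexan-2-one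
Conditions: Dess–Martin periodinane, NaHCO3, CH2Cl2, 0 °C → rt
Reagents that add atoms: none
Why: Dess–Martin oxidation, in which only the secondary alcohol can react and the buffered, near-neutral medium should avoid retro-aldol cleavage or dehydration of the β-hydroxy ketone.

Step 5
Reactants: 7
Product: 8 triethyl({(1S,4R,5R)-4-[(triethylsilyl)oxy]-4-[(triisopropylsilyl)ethynyl]-6-oxabicyclo[3.1.0]hex-2-en-2-yl}oxy)silane (triethylsilyl enol ether of the syn-epoxy cyclopentanone with the tertiary alcohol also silylated)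
Conditions: Et3SiOTf (excess), Et3N, CH2Cl2, −78 → 0 °C; filtration through Et3N-deactivated silica
Reagents that add atoms: triethylsilyl trifluoromethanesulfonate, CC[Si](CC)(CC)OS(=O)(=O)C(F)(F)F
Why: Soft enolisation with a silyl triflate and an amine, in which the tertiary alcohol is silylated first and the carbonyl is then O-silylated and deprotonated at the only α-carbon with removable hydrogens (the CH2 that becomes C3), no free enolate being formed so that β-elimination of the C4 oxygen should be suppressed.

Step 6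
Reactants: 8; 9 bromoform
Product: 11 (1S,5R,6R)-3-bromo-5-[(triethylsilyl)oxy]-5-[(triisopropylsilyl)ethynyl]-7-oxabicyclo[4.1.0]hept-3-en-2-one (2-bromo-5,6-epoxy enone of ring A), via dibromocyclopropane adduct 10 (not isolated)
Conditions: KOtBu, pentane, slow addition of 9, −20 °C → rt
Reagents that add atoms: none
Why: KOtBu converts CHBr3 into free dibromocarbene, which adds in a concerted cheletropic [2+1] manner to the most electron-rich π bond of 8, the silyl enol ether, to give 10; the endo bromide of 10 then ionises while the bond shared by the two fused rings opens in a disrotatory two-electron electrocyclic process pushed by the siloxy oxygen, and transfer of the silyl group to bromide leaves the enone with bromine on the inserted carbon. The closest known reaction type is the dihalocarbene ring expansion of cyclic silyl enol ethers to 2-halocycloalk-2-enones. The three-membered ring is closed by intermolecular carbene cycloaddition, and the six-membered ring is not closed by a cyclisation at all but arises from cleavage of the internal cyclopropane bond, so no ring-closure geometry has to be met. No stereocentre is created, because both cyclopropane carbons end as sp2 centres and C4, C5 and C6 are spectators that keep the configuration set in steps 1 and 2. The step needs site selectivity, which is fixed because the ketone could enolise only toward the future C3 (its other α-carbon is an oxirane CH), and chemoselectivity over the alkyne, which the low nucleophilicity and steric shielding of the silylalkyne secure. Keeping the alkoxide as a suspension in a hydrocarbon at low temperature should limit its attack on the enol ether and on the product.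

Step 7
Reactants: 12 hexanoyl chloride; 13 (R)-4-benzyloxazolidin-2-one
Product: 14 (R)-4-benzyl-3-hexanoyloxazolidin-2-one
Conditions: Et3N, DMAP (cat.), CH2Cl2, 0 °C → rt
Reagents that add atoms: none
Why: DMAP-catalysed N-acylation of the oxazolidinone by the acid chloride, a standard way to load the auxiliary.

Step 8
Reactants: 14
Product: 16 (R)-4-benzyl-3-[(R)-2-methylhexanoyl]oxazolidin-2-one, via sodium Z-enolate 15 (not isolated)
Conditions: NaN(SiMe3)2, THF, −78 °C; then MeI, −78 °C
Reagents that add atoms: iodomethane, CI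
Why: Evans asymmetric alkylation, in which the chelated Z-enolate is methylated on the face opposite the benzyl group and this sets the future C6 of the side chain as R.

Step 9
Reactants: 16
Product: 17 (R)-2-methylhexan-1-ol
Conditions: LiBH4, H2O (1 equiv), Et2O, 0 °C
Reagents that add atoms: none
Why: Reductive cleavage of the imide with LiBH4, which releases the primary alcohol without epimerisation and returns the auxiliary.

Step 10
Reactants: 17; 18 2-(triphenylphosphoranylidene)propanal
Product: 20 (2E,4R)-2,4-dimethyloct-2-enal, via (R)-2-methylhexanal 19 (not isolated)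
Conditions: TEMPO (cat.), PhI(OAc)2, CH2Cl2, rt; then 18, toluene, 90 °C
Reagents that add atoms: none
Why: Oxoammonium-mediated oxidation to the aldehyde followed in the same flask by Wittig olefination with a stabilised formyl ylide, which should give the E trisubstituted enal while the epimerisable aldehyde is never isolated.

Step 11
Reactants: 20; 21 diethyl (2-amino-2-oxoethyl)phosphonate
Product: 23 (2E,4E,6R)-4,6-dimethyldeca-2,4-dienamide, via sodium phosphonate carbanion 22 (not isolated)
Conditions: 21, NaH, THF, 0 °C; then 20, −20 °C → rt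
Reagents that add atoms: none
Why: Horner–Wadsworth–Emmons olefination with a stabilised phosphonoacetamide anion, which should give the E enamide directly as the primary amide, addition of the enal to the preformed anion keeping the C6 centre away from base.

Step 12
Reactants: 24 cyclopentane-1,3-dione
Product: 25 2-(hydroxyimino)cyclopentane-1,3-dione
Conditions: NaNO2, aq. HCl, 0 °C
Reagents that add atoms: sodium nitrite, [Na+].[O-]N=O
Why: α-Nitrosation of the 1,3-dione at its doubly activated C2 followed by tautomerisation to the oxime.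

Step 13
Reactants: 25
Product: 26 2-amino-3-hydroxycyclopent-2-en-1-one hydrochloride
Conditions: H2 (1 atm), Pd/C, HCl, EtOH, rt
Reagents that add atoms: hydrogen chloride, Cl
Why: Catalytic hydrogenation of the oxime to the primary amine, trapped as its hydrochloride so that the self-condensing free aminodione never accumulates.

Step 14
Reactants: 27 ethyl (E)-4-oxobut-2-enoate; 28 iodoform
Product: 29 ethyl (2E,4E)-5-iodopenta-2,4-dienoate
Conditions: CrCl2, THF, 0 °C
Reagents that add atoms: none
Why: Takai iodo-olefination of the aldehyde, which is E-selective and leaves the conjugated ester untouched.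

Step 15
Reactants: 29
Product: 30 (2E,4E)-5-iodopenta-2,4-dienoic acid
Conditions: LiOH, THF/H2O, 0 °C → rt; then aq. HCl
Reagents that add atoms: lithium hydroxide, [Li+].[OH-]
Why: Ester saponification under mild conditions that do not disturb the vinyl iodide or the diene geometry.

Step 16
Reactants: 30; 26
Product: 32 (2E,4E)-N-(2-hydroxy-5-oxocyclopent-1-en-1-yl)-5-iodopenta-2,4-dienamide, via acid chloride 31 (not isolated)
Conditions: (COCl)2, DMF (cat.), CH2Cl2, 0 °C → rt; concentrate; then 26, Et3N, CH2Cl2, 0 °C → rt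
Reagents that add atoms: none
Why: Acid chloride formation and N-acylation of the amine liberated in situ, any O-acylated enol isomer being expected to migrate to the more stable hydrogen-bonded N-acyl form under the basic conditions.

Step 17
Reactants: 11; 23
Product: 33 (2E,4E,6R)-4,6-dimethyl-N-{(1S,5R,6R)-2-oxo-5-[(triethylsilyl)oxy]-5-[(triisopropylsilyl)ethynyl]-7-oxabicyclo[4.1.0]hept-3-en-3-yl}deca-2,4-dienamide
Conditions: CuI (cat.), N,N'-dimethylethylenediamine, K2CO3, toluene, 70 °C
Reagents that add atoms: none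
Why: CuI/diamine-catalysed Ullmann–Goldberg-type N-vinylation of a primary amide by a vinyl bromide, which forms the C2–N bond with retention of the alkene position under a weak, heterogeneous base that the oxirane and silyl groups should tolerate.

Step 18
Reactants: 33
Product: 34 (2E,4E,6R)-N-[(1S,5R,6R)-5-ethynyl-5-hydroxy-2-oxo-7-oxabicyclo[4.1.0]hept-3-en-3-yl]-4,6-dimethyldeca-2,4-dienamide
Conditions: Bu4NF, AcOH, THF, 0 °C → rt
Reagents that add atoms: none
Why: Fluoride-induced cleavage of both the alkynyl C–Si bond and the tertiary O–Si bond in one operation, buffered with acetic acid to protect the epoxy enone, the syn arrangement of hydroxyl and oxirane excluding a Payne-type epoxide migration.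

Step 19
Reactants: 34
Product: 35 (2E,4E,6R)-N-{(1S,5R,6R)-5-hydroxy-2-oxo-5-[(E)-2-(tributylstannyl)ethenyl]-7-oxabicyclo[4.1.0]hept-3-en-3-yl}-4,6-dimethyldeca-2,4-dienamide
Conditions: Bu3SnH (slow addition), PdCl2(PPh3)2 (cat.), THF, 0 °C
Reagents that add atoms: tributyltin hydride, CCCC[SnH](CCCC)CCCC
Why: Palladium-catalysed syn-hydrostannylation of a terminal alkyne, in which the quaternary propargylic carbon should steer tin to the terminal carbon and give the E vinylstannane faster than the tin hydride can reduce the enone.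

Step 20
Reactants: 35; 32
Product: 36 (2E,4E,6R)-N-[(1S,5S,6R)-5-hydroxy-5-{(1E,3E,5E)-7-[(2-hydroxy-5-oxocyclopent-1-en-1-yl)amino]-7-oxohepta-1,3,5-trien-1-yl}-2-oxo-7-oxabicyclo[4.1.0]hept-3-en-3-yl]-4,6-dimethyldeca-2,4-dienamide (target)
Conditions: Pd2(dba)3 (cat.), AsPh3, DMF, rt, dark
Reagents that add atoms: none
Why: Stille cross-coupling of the vinylstannane with the dienyl iodide under ligand-accelerated room-temperature conditions, which joins C(sp2)–C(sp2) with retention of both alkene geometries and should tolerate the free hydroxyl, the oxirane and both amides.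

**Compound list**

1 | (R)-4-[(tert-butyldimethylsilyl)oxy]cyclopent-2-en-1-one | O=C1C=C[C@H](O[Si](C)(C)C(C)(C)C)C1 | starting material
2 | (triisopropylsilyl)acetylene | C#C[Si](C(C)C)(C(C)C)C(C)C | starting material
3 | lithium (triisopropylsilyl)acetylide | [Li]C#C[Si](C(C)C)(C(C)C)C(C)C | intermediate (not isolated)
4 | (1S,4R)-4-[(tert-butyldimethylsilyl)oxy]-1-[(triisopropylsilyl)ethynyl]cyclopent-2-en-1-ol | O[C@]1(C#C[Si](C(C)C)(C(C)C)C(C)C)C=C[C@H](O[Si](C)(C)C(C)(C)C)C1 | intermediate
5 | (1R,2R,4R,5S)-4-[(tert-butyldimethylsilyl)oxy]-2-[(triisopropylsilyl)ethynyl]-6-oxabicyclo[3.1.0]hexan-2-ol | O[C@]1(C#C[Si](C(C)C)(C(C)C)C(C)C)[C@@H]2O[C@@H]2[C@H](O[Si](C)(C)C(C)(C)C)C1 | intermediate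
6 | (1R,2R,4R,5R)-2-[(triisopropylsilyl)ethynyl]-6-oxabicyclo[3.1.0]hexane-2,4-diol | O[C@]1(C#C[Si](C(C)C)(C(C)C)C(C)C)[C@@H]2O[C@@H]2[C@H](O)C1 | intermediate
7 | (1S,4R,5R)-4-hydroxy-4-[(triisopropylsilyl)ethynyl]-6-oxabicyclo[3.1.0]hexan-2-one | O[C@]1(C#C[Si](C(C)C)(C(C)C)C(C)C)[C@@H]2O[C@@H]2C(=O)C1 | intermediate
8 | triethyl({(1S,4R,5R)-4-[(triethylsilyl)oxy]-4-[(triisopropylsilyl)ethynyl]-6-oxabicyclo[3.1.0]hex-2-en-2-yl}oxy)silane | CC[Si](CC)(CC)OC1=C[C@@](O[Si](CC)(CC)CC)(C#C[Si](C(C)C)(C(C)C)C(C)C)[C@@H]2O[C@@H]21 | intermediate (key-step precursor)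
9 | bromoform | BrC(Br)Br | starting material
10 | 6,6-dibromo-2,3-epoxy-1,4-bis[(triethylsilyl)oxy]-4-[(triisopropylsilyl)ethynyl]bicyclo[3.1.0]hexane (cyclopropane drawn on the face opposite the oxirane; either face leads to 11) | CC[Si](CC)(CC)O[C@]12C(Br)(Br)[C@H]1[C@@](O[Si](CC)(CC)CC)(C#C[Si](C(C)C)(C(C)C)C(C)C)[C@@H]1O[C@@H]12 | intermediate (not isolated)
11 | (1S,5R,6R)-3-bromo-5-[(triethylsilyl)oxy]-5-[(triisopropylsilyl)ethynyl]-7-oxabicyclo[4.1.0]hept-3-en-2-one | BrC1=C[C@@](O[Si](CC)(CC)CC)(C#C[Si](C(C)C)(C(C)C)C(C)C)[C@@H]2O[C@@H]2C1=O | intermediate (key-step product)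
12 | hexanoyl chloride | CCCCCC(Cl)=O | starting material
13 | (R)-4-benzyloxazolidin-2-one | O=C1N[C@H](Cc2ccccc2)CO1 | starting material
14 | (R)-4-benzyl-3-hexanoyloxazolidin-2-one | CCCCCC(=O)N1[C@H](Cc2ccccc2)COC1=O | intermediate
15 | sodium Z-enolate of 14 | CCCC/C=C(\[O-])N1[C@H](Cc2ccccc2)COC1=O.[Na+] | intermediate (not isolated)
16 | (R)-4-benzyl-3-[(R)-2-methylhexanoyl]oxazolidin-2-one | CCCC[C@@H](C)C(=O)N1[C@H](Cc2ccccc2)COC1=O | intermediate
17 | (R)-2-methylhexan-1-ol | CCCC[C@@H](C)CO | intermediate
18 | 2-(triphenylphosphoranylidene)propanal | CC(C=O)=P(c1ccccc1)(c1ccccc1)c1ccccc1 | starting material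
19 | (R)-2-methylhexanal | CCCC[C@@H](C)C=O | intermediate (not isolated)
20 | (2E,4R)-2,4-dimethyloct-2-enal | CCCC[C@@H](C)/C=C(C)/C=O | intermediate
21 | diethyl (2-amino-2-oxoethyl)phosphonate | CCOP(=O)(CC(N)=O)OCC | starting material
22 | sodium salt of the carbanion of 21 | CCOP(=O)([CH-]C(N)=O)OCC.[Na+] | intermediate (not isolated)
23 | (2E,4E,6R)-4,6-dimethyldeca-2,4-dienamide | CCCC[C@@H](C)/C=C(C)/C=C/C(N)=O | intermediate
24 | cyclopentane-1,3-dione | O=C1CCC(=O)C1 | starting material
25 | 2-(hydroxyimino)cyclopentane-1,3-dione | O=C1CCC(=O)C1=NO | intermediate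
26 | 2-amino-3-hydroxycyclopent-2-en-1-one hydrochloride | NC1=C(O)CCC1=O.Cl | intermediate
27 | ethyl (E)-4-oxobut-2-enoate | CCOC(=O)/C=C/C=O | starting material
28 | iodoform | IC(I)I | starting material
29 | ethyl (2E,4E)-5-iodopenta-2,4-dienoate | CCOC(=O)/C=C/C=C/I | intermediate
30 | (2E,4E)-5-iodopenta-2,4-dienoic acid | OC(=O)/C=C/C=C/I | intermediate
31 | (2E,4E)-5-iodopenta-2,4-dienoyl chloride | ClC(=O)/C=C/C=C/I | intermediate (not isolated)
32 | (2E,4E)-N-(2-hydroxy-5-oxocyclopent-1-en-1-yl)-5-iodopenta-2,4-dienamide | O=C(/C=C/C=C/I)NC1=C(O)CCC1=O | intermediate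
33 | (2E,4E,6R)-4,6-dimethyl-N-{(1S,5R,6R)-2-oxo-5-[(triethylsilyl)oxy]-5-[(triisopropylsilyl)ethynyl]-7-oxabicyclo[4.1.0]hept-3-en-3-yl}deca-2,4-dienamide | CCCC[C@@H](C)/C=C(C)/C=C/C(=O)NC1=C[C@@](O[Si](CC)(CC)CC)(C#C[Si](C(C)C)(C(C)C)C(C)C)[C@@H]2O[C@@H]2C1=O | intermediate
34 | (2E,4E,6R)-N-[(1S,5R,6R)-5-ethynyl-5-hydroxy-2-oxo-7-oxabicyclo[4.1.0]hept-3-en-3-yl]-4,6-dimethyldeca-2,4-dienamide | CCCC[C@@H](C)/C=C(C)/C=C/C(=O)NC1=C[C@@](O)(C#C)[C@@H]2O[C@@H]2C1=O | intermediate
35 | (2E,4E,6R)-N-{(1S,5R,6R)-5-hydroxy-2-oxo-5-[(E)-2-(tributylstannyl)ethenyl]-7-oxabicyclo[4.1.0]hept-3-en-3-yl}-4,6-dimethyldeca-2,4-dienamide | CCCC[C@@H](C)/C=C(C)/C=C/C(=O)NC1=C[C@@](O)(/C=C/[Sn](CCCC)(CCCC)CCCC)[C@@H]2O[C@@H]2C1=O | intermediate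
36 | (2E,4E,6R)-N-[(1S,5S,6R)-5-hydroxy-5-{(1E,3E,5E)-7-[(2-hydroxy-5-oxocyclopent-1-en-1-yl)amino]-7-oxohepta-1,3,5-trien-1-yl}-2-oxo-7-oxabicyclo[4.1.0]hept-3-en-3-yl]-4,6-dimethyldeca-2,4-dienamide | CCCC[C@@H](C)/C=C(C)/C=C/C(=O)NC1=C[C@@](O)(/C=C/C=C/C=C/C(=O)NC2=C(O)CCC2=O)[C@@H]2O[C@@H]2C1=O | target

**Step count**

- Total: 20 steps.
- Longest linear sequence: 10 steps (steps 1–6, then 17–20). The side chain (steps 7–11) and the ring B fragment (steps 12–16) are shorter branches.

**Steps most likely to fail, with fallbacks**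

1. Step 6 (carbene ring expansion). What may go wrong: the alkoxide may cleave the silyl enol ether, after which the liberated enolate can expel the C4 oxygen. Alkoxide may also attack the bromo enone as it forms, or the dibromocyclopropane may open incompletely. Fallback (carbon inserted as CH2, halogen added afterwards): starting from 8, Simmons–Smith cyclopropanation (Et2Zn, CH2I2, CH2Cl2, 0 °C) should give 2,3-epoxy-1,4-bis[(triethylsilyl)oxy]-4-[(triisopropylsilyl)ethynyl]bicyclo[3.1.0]hexane F1. FeCl3 in DMF should then cleave the shared cyclopropane bond oxidatively to the ring-enlarged 3-chloro-5,6-epoxy-4-[(triethylsilyl)oxy]-4-[(triisopropylsilyl)ethynyl]cyclohexan-1-one F2, and NaOAc in MeOH should eliminate HCl to (1S,5R,6R)-5-[(triethylsilyl)oxy]-5-[(triisopropylsilyl)ethynyl]-7-oxabicyclo[4.1.0]hept-3-en-2-one F3. Addition of Br2 (CH2Cl2, −20 °C) to the 2,3-dibromo ketone F4 and dehydrobromination with Et3N come back to the route at 11.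

2. Step 17 (C2–N coupling). What may go wrong: slow turnover of the copper amidate with the hindered, electron-poor bromo enone; conjugate addition of the amide followed by ring closure onto the C–Br carbon; base-induced degradation of the epoxy enone on prolonged heating. Fallback (nitrogen introduced as a free amine and acylated afterwards): starting from 11, zerovalent-palladium-catalysed coupling with benzophenone imine (Pd2(dba)3, BINAP, Cs2CO3, toluene) should give (1S,5R,6R)-3-[(diphenylmethylidene)amino]-5-[(triethylsilyl)oxy]-5-[(triisopropylsilyl)ethynyl]-7-oxabicyclo[4.1.0]hept-3-en-2-one F5. Aqueous citric acid in THF should release (1S,5R,6R)-3-amino-5-[(triethylsilyl)oxy]-5-[(triisopropylsilyl)ethynyl]-7-oxabicyclo[4.1.0]hept-3-en-2-one F6. In parallel, enal 20 is condensed with malonic acid (pyridine, piperidine, Knoevenagel–Doebner) to (2E,4E,6R)-4,6-dimethyldeca-2,4-dienoic acid F7, which (COCl)2 converts into (2E,4E,6R)-4,6-dimethyldeca-2,4-dienoyl chloride F8. Acylation of F6 with F8 (pyridine, CH2Cl2, 0 °C) comes back to the route at 33.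

3. Step 19 (hydrostannylation). What may go wrong: delivery of tin to the internal alkyne carbon, conjugate reduction of the amido enone or reductive opening of the oxirane by the tin hydride, and protodestannylation on purification. Fallback (no tin hydride; the alkene is made by coupling first and trans-reduction second): starting from 34 and 32, Sonogashira coupling (PdCl2(PPh3)2, CuI, i-Pr2NH, THF, rt) should give the dienyne, the 6,7-didehydro analogue of the target F9. Ruthenium-catalysed trans-hydrosilylation ([Cp*Ru(MeCN)3]PF6, (EtO)3SiH, CH2Cl2, 0 °C) should give the vinylsilane carrying a triethoxysilyl group on chain carbon 6 F10; the other regioisomer would converge on the same product. Protodesilylation with retention (CuI, Bu4NF, THF, 0 °C) then delivers the E alkene, so this path replaces step 20 as well and comes back to the route at 36.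

**Further compounds**

F1 | step 6 | 2,3-epoxy-1,4-bis[(triethylsilyl)oxy]-4-[(triisopropylsilyl)ethynyl]bicyclo[3.1.0]hexane | CC[Si](CC)(CC)O[C@]12C[C@H]1[C@@](O[Si](CC)(CC)CC)(C#C[Si](C(C)C)(C(C)C)C(C)C)[C@@H]1O[C@@H]12
F2 | step 6 | 3-chloro-5,6-epoxy-4-[(triethylsilyl)oxy]-4-[(triisopropylsilyl)ethynyl]cyclohexan-1-one (C3 epimers) | C1C(Cl)[C@@](O[Si](CC)(CC)CC)(C#C[Si](C(C)C)(C(C)C)C(C)C)[C@@H]2O[C@@H]2C1=O
F3 | step 6 | (1S,5R,6R)-5-[(triethylsilyl)oxy]-5-[(triisopropylsilyl)ethynyl]-7-oxabicyclo[4.1.0]hept-3-en-2-one | C1=C[C@@](O[Si](CC)(CC)CC)(C#C[Si](C(C)C)(C(C)C)C(C)C)[C@@H]2O[C@@H]2C1=O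
F4 | step 6 | 2,3-dibromo-5,6-epoxy-4-[(triethylsilyl)oxy]-4-[(triisopropylsilyl)ethynyl]cyclohexan-1-one (C2/C3 isomers) | BrC1C(Br)[C@@](O[Si](CC)(CC)CC)(C#C[Si](C(C)C)(C(C)C)C(C)C)[C@@H]2O[C@@H]2C1=O
F5 | step 17 | (1S,5R,6R)-3-[(diphenylmethylidene)amino]-5-[(triethylsilyl)oxy]-5-[(triisopropylsilyl)ethynyl]-7-oxabicyclo[4.1.0]hept-3-en-2-one | C(c1ccccc1)(c1ccccc1)=NC1=C[C@@](O[Si](CC)(CC)CC)(C#C[Si](C(C)C)(C(C)C)C(C)C)[C@@H]2O[C@@H]2C1=O
F6 | step 17 | (1S,5R,6R)-3-amino-5-[(triethylsilyl)oxy]-5-[(triisopropylsilyl)ethynyl]-7-oxabicyclo[4.1.0]hept-3-en-2-one | NC1=C[C@@](O[Si](CC)(CC)CC)(C#C[Si](C(C)C)(C(C)C)C(C)C)[C@@H]2O[C@@H]2C1=O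
F7 | step 17 | (2E,4E,6R)-4,6-dimethyldeca-2,4-dienoic acid | CCCC[C@@H](C)/C=C(C)/C=C/C(O)=O
F8 | step 17 | (2E,4E,6R)-4,6-dimethyldeca-2,4-dienoyl chloride | CCCC[C@@H](C)/C=C(C)/C=C/C(Cl)=O
F9 | step 19 | (2E,4E,6R)-N-[(1S,5R,6R)-5-hydroxy-5-{(3E,5E)-7-[(2-hydroxy-5-oxocyclopent-1-en-1-yl)amino]-7-oxohepta-3,5-dien-1-yn-1-yl}-2-oxo-7-oxabicyclo[4.1.0]hept-3-en-3-yl]-4,6-dimethyldeca-2,4-dienamide | CCCC[C@@H](C)/C=C(C)/C=C/C(=O)NC1=C[C@@](O)(C#C/C=C/C=C/C(=O)NC2=C(O)CCC2=O)[C@@H]2O[C@@H]2C1=O
F10 | step 19 | vinylsilane from trans-hydrosilylation of F9, triethoxysilyl group on chain carbon 6 with the carbon chain E | CCCC[C@@H](C)/C=C(C)/C=C/C(=O)NC1=C[C@@](O)(/C=C(\[Si](OCC)(OCC)OCC)/C=C/C=C/C(=O)NC2=C(O)CCC2=O)[C@@H]2O[C@@H]2C1=O
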